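The easy step first: you asked for a quick number and suspected that the dimer costs little, and E by its first step alone has a half-life of 4.33 s, short against the hour.

    E → Z (k1 = 0.16 s⁻¹)
    Z ⇌ J (K2 = 1.1, k2 = 0.036 s⁻¹)
    Z ⇌ G (K3 = 61, k3 = 0.010 s⁻¹)
    2 E → E2 (k4 = 4.7 M⁻¹ s⁻¹)

E 1.0 mM; time 1.0 h

- in percentages every species weighs as the E in it: one E2 counts as two
- two of one species on the left: rate k times its square, two consumed each time
- the reaction counts as stopped when no species that holds the E changes by six tenths of a point or more over the second half of the time
- run time (flask): 1.0 h

1. at 1.0 h, what has stopped the reaction, if anything has (it is still moving / forward and back rates have come level / all of E has reacted)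
2. share of the E used up at 1.0 h
3. J at 1.0 h, in percent of the E charged
4. G at 1.0 h, in percent of the E charged
5. Z at 1.0 h, in percent of the E charged

**Race number.** E has two exits. We call the race number the rate at which E goes to E2 over the rate at which it goes to Z, at the start: 0.0588. The even race, with both exits equal, is 1, and this flask stands far below it. The dimer exit goes with the square of [E], so the race number falls as [E] falls. Summed over that fall, the share reaching Z is ln(1 + x)/x, which is 97.2%, so your hunch holds here.

**Even weights.** With both balance constants at 1, Z, J and G would weigh the same. Here the weights are 1, 1.1 and 61. Z and J together feed G with a time constant near 3.38 min, so the hour is long enough for thermodynamic control among the three, after kinetic control at E's exits.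

**Our numbers.** We expect G at 93.9%, J at 1.69%, Z at 1.54%, and E used to 100%. The steps taking E run one way, and their clock is shorter than the balance's, so we name the stop as all of E has reacted.

**The forecast.** It gives forward and back rates have come level, with G 93.9%, J 1.69%, Z 1.54% and conversion 100%, holding that “the flask is at equilibrium, not merely out of E”.

**The result.** At 1.0 h the flask reads all of E has reacted, with G 93.9%, J 1.69%, Z 1.54% and conversion 100%. The biggest change of a share over the second half of the run was 0.024 percentage points, with 0% of E left. The race number leaves 2.80% of the charge for E2, and this flask holds 2.83%.

**Richer flask.** With 4.0 mM of E in the neighbour flask, the race number grows with the charge to 0.235. The share reaching Z is then 89.8%, which puts G at 86.8% and E2 at 10.2%. The neighbour flask gives G 86.8% and E2 10.2%.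

Its constants are those of an exercise; the run is a simulation.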